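**Retrosynthetic overview**

- The strategy rests on ring A: O1 sits on C8a and the C4 carbonyl on the neighbouring C4a, with oxygen on C5 (next to C4a) and on C7. This is the pattern left when a carboxylate adds across a 3,5-dioxygenated benzyne and its acyl group shifts to the ortho carbon.
- Key disconnection: O1–C8a, C4–C4a and O1–C2 are cut together. This gives a 3,5-bis(MOM)benzyne (from its 2-silylaryl triflate) and a 2-arylacrylic acid that carries C2, C3, C4 and all of ring B. Rings A and B are bought; ring C is the only ring formed, in the key step.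
- Aryne precursor: from phloroglucinol by bis-MOM protection, carbamate-directed ortho-silylation and carbamate-to-triflate exchange.
- Acid: from acetovanillone by bromination, OMe/OH transposition, MOM protection, Suzuki prenylation, enol triflation and hydroxycarbonylation.
- C3 is set after ring closure: Ru transfer hydrogenation with dynamic kinetic resolution gives the cis-(3S,4S)-alcohol, which is reoxidised and freed of its MOM groups.

Key step: step 12

Remark: the (S,S)-TsDPEN ruthenium catalyst is assumed to deliver hydride with the facial sense it shows for chroman-4-one (S carbinol); if the alcohol of step 13 proves to be the enantiomer, the (R,R)-catalyst is used instead.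

**Route**

Step 1
Reactants: 1 phloroglucinol (benzene-1,3,5-triol, anhydrous)
Product: 2 3,5-bis(methoxymethoxy)phenol
Conditions: MOMCl (2.0 equiv), i-Pr2NEt, DMF/CH2Cl2, 0 °C to rt; chromatography
Reagents that add atoms: chloromethyl methyl ether COCCl
Why: O-alkylation of the threefold symmetric triphenol with two equivalents of MOMCl should give the bis-ether as the main part of a statistical mixture, from which the mono- and tris-ethers can be separated and recycled.

Step 2
Reactants: 2 3,5-bis(methoxymethoxy)phenol
Product: 3 3,5-bis(methoxymethoxy)phenyl N-(propan-2-yl)carbamate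
Conditions: i-PrNCO, Et3N (cat.), CH2Cl2, rt
Reagents that add atoms: isopropyl isocyanate CC(C)N=C=O
Why: Amine-catalysed addition of the phenol to the isocyanate (carbamoylation) installs a strong ortho-directing group that can later be removed under mild base.

Step 3
Reactants: 3 3,5-bis(methoxymethoxy)phenyl N-(propan-2-yl)carbamate
Product: 6 3,5-bis(methoxymethoxy)-2-(trimethylsilyl)phenyl N-(propan-2-yl)carbamate, via N-silyl carbamate 4 (not isolated), via C-silylated N-silyl carbamate 5 (not isolated)
Conditions: TBSOTf, TMEDA, Et2O, 0 °C to rt; n-BuLi, TMEDA, −78 °C; TMSCl, −78 °C to rt; aq. citric acid work-up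
Reagents that add atoms: chlorotrimethylsilane C[Si](C)(C)Cl; tert-butyldimethylsilyl triflate CC(C)(C)[Si](C)(C)OS(=O)(=O)C(F)(F)F (its atoms stay only in 4 and 5)
Why: Directed ortho-metalation: the N-silylated carbamate is the strongest directing group on the ring and, reinforced by the neighbouring MOM ether, should steer lithiation to the carbon between them (two equivalent sites) in preference to the carbon between the two MOM ethers; silylation and hydrolysis of the N–Si bond on work-up give 6.

Step 4
Reactants: 6 3,5-bis(methoxymethoxy)-2-(trimethylsilyl)phenyl N-(propan-2-yl)carbamate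
Product: 8 3,5-bis(methoxymethoxy)-2-(trimethylsilyl)phenyl trifluoromethanesulfonate, via silylphenol 7 (not isolated)
Conditions: DBU, Et2NH, MeCN, 40 °C; then PhNTf2, rt (one flask)
Reagents that add atoms: N-phenylbis(trifluoromethanesulfonimide) O=S(=O)(N(c1ccccc1)S(=O)(=O)C(F)(F)F)C(F)(F)F
Why: DBU expels isopropyl isocyanate from the N–H carbamate (E1cB), diethylamine traps it as a urea, and the liberated phenoxide is sulfonylated in situ by the mild triflating agent, which avoids isolating the sensitive ortho-silylphenol.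

Step 5
Reactants: 9 acetovanillone, 1-(4-hydroxy-3-methoxyphenyl)ethanone
Product: 10 1-(3-bromo-4-hydroxy-5-methoxyphenyl)ethanone
Conditions: Br2, NaOAc, AcOH, rt
Reagents that add atoms: bromine BrBr
Why: Electrophilic aromatic bromination goes to the only free position ortho to the phenol (para is blocked by the acetyl group), and the acetate buffer keeps the ketone from brominating at its methyl group.

Step 6
Reactants: 10 1-(3-bromo-4-hydroxy-5-methoxyphenyl)ethanone
Product: 11 1-(3-bromo-4,5-dihydroxyphenyl)ethanone
Conditions: AlCl3, pyridine, CH2Cl2, reflux; aq. HCl work-up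
Reagents that add atoms: none
Why: Chelation-assisted ether cleavage: the aluminium phenoxide binds the neighbouring methoxy oxygen and chloride removes the methyl group, a demethylation that is specific to 2-methoxyphenols and leaves the bromide and ketone alone.

Step 7
Reactants: 11 1-(3-bromo-4,5-dihydroxyphenyl)ethanone
Product: 12 1-(3-bromo-5-hydroxy-4-methoxyphenyl)ethanone
Conditions: MeI (1.1 equiv), Li2CO3, DMF, 40 °C
Reagents that add atoms: iodomethane CI
Why: The hydroxyl para to the acetyl group and ortho to bromine is the more acidic one, so the weak base should form that phenoxide selectively and the Williamson methylation should take place there, completing the OMe/OH transposition.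

Step 8
Reactants: 12 1-(3-bromo-5-hydroxy-4-methoxyphenyl)ethanone
Product: 13 1-[3-bromo-4-methoxy-5-(methoxymethoxy)phenyl]ethanone
Conditions: MOMCl, i-Pr2NEt, CH2Cl2, 0 °C to rt
Reagents that add atoms: chloromethyl methyl ether COCCl
Why: Standard MOM protection of the remaining phenol gives a group that withstands hydroxide, amide base, fluoride at high temperature and hydride transfer, and that leaves with the ring A MOM ethers at the end.

Step 9
Reactants: 13 1-[3-bromo-4-methoxy-5-(methoxymethoxy)phenyl]ethanone; 14 prenylboronic acid pinacol ester, 4,4,5,5-tetramethyl-2-(3-methylbut-2-enyl)-1,3,2-dioxaborolane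
Product: 15 1-[4-methoxy-3-(methoxymethoxy)-5-(3-methylbut-2-enyl)phenyl]ethanone
Conditions: PdCl2(IPent)(3-chloropyridine) (2 mol%; IPent = 1,3-bis[2,6-di(pentan-3-yl)phenyl]imidazol-2-ylidene), aq. KOH, THF, 70 °C
Reagents that add atoms: none
Why: Suzuki–Miyaura coupling of an allylboronate: the very bulky carbene ligand disfavours the tertiary σ-allyl palladium intermediate, so reductive elimination should occur at the primary terminus and give the linear prenyl arene and not the reverse-prenyl isomer; the electron-rich methyl ketone and the MOM ether tolerate the biphasic hydroxide.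

Step 10
Reactants: 15 1-[4-methoxy-3-(methoxymethoxy)-5-(3-methylbut-2-enyl)phenyl]ethanone
Product: 16 1-[4-methoxy-3-(methoxymethoxy)-5-(3-methylbut-2-enyl)phenyl]ethenyl trifluoromethanesulfonate
Conditions: KN(SiMe3)2, THF, −78 °C; PhNTf2, −78 to 0 °C; Et3N-deactivated silica
Reagents that add atoms: N-phenylbis(trifluoromethanesulfonimide) O=S(=O)(N(c1ccccc1)S(=O)(=O)C(F)(F)F)C(F)(F)F
Why: The methyl ketone has only one enolisable position, and O-sulfonylation of its potassium enolate gives the 1-arylvinyl triflate (enol triflate formation) without touching the prenyl or MOM groups.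

Step 11
Reactants: 16 1-[4-methoxy-3-(methoxymethoxy)-5-(3-methylbut-2-enyl)phenyl]ethenyl trifluoromethanesulfonate
Product: 18 2-[4-methoxy-3-(methoxymethoxy)-5-(3-methylbut-2-enyl)phenyl]prop-2-enoic acid, via mixed acetic anhydride 17 (not isolated)
Conditions: Pd(OAc)2, PPh3, KOAc, CO (1 atm), DMF, rt to 40 °C; then H2O, aq. citric acid to pH 4; used at once
Reagents that add atoms: carbon monoxide [C-]#[O+]; potassium acetate CC(=O)[O-].[K+] (its oxygen bridges anhydride 17); water O (hydrolysis of 17)
Why: Palladium-catalysed hydroxycarbonylation of a vinyl triflate: oxidative addition to zerovalent palladium, CO insertion and capture of the acyl-palladium by acetate give a mixed anhydride that is hydrolysed on work-up, so the acrylic acid forms under neutral conditions that spare the MOM ether and the prenyl alkene.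

Step 12
Reactants: 8 3,5-bis(methoxymethoxy)-2-(trimethylsilyl)phenyl trifluoromethanesulfonate (1.5 equiv); 18 2-[4-methoxy-3-(methoxymethoxy)-5-(3-methylbut-2-enyl)phenyl]prop-2-enoic acid
Product: 21 (±)-5,7-bis(methoxymethoxy)-3-[4-methoxy-3-(methoxymethoxy)-5-(3-methylbut-2-enyl)phenyl]chroman-4-one, via aryne 19 (not isolated), via hydroxyaryl enone 20 (not isolated)
Conditions: CsF (4 equiv), BHT (cat.), THF, 125 °C, sealed tube
Reagents that add atoms: none
Why: Fluoride removes the silyl group of 8 and expels triflate to give aryne 19; the caesium carboxylate of 18 adds through oxygen to the aryne carbon remote from the flanking MOM ether, and the aryl anion formed beside that ether attacks the ester carbonyl and the four-membered adduct opens (a net 1,3 O-to-C acyl shift), which forms O1–C8a and C4–C4a and gives the phenoxide of enone 20. The closest known reaction type is the insertion of arynes into the acyl C–O bond of carboxylic acids, which with acrylic acids runs on to chroman-4-ones. Ring C then closes by 6-endo-trig oxa-Michael addition of the phenoxide to the unsubstituted methylene (O1–C2), giving an aryl-stabilised enolate. C3 arises by unselective protonation of this enolate, so 21 is racemic and its configuration is left to step 13. The step needs regioselective addition to the unsymmetrical aryne, and this is secured by the C–O bond beside the triple bond, which polarises the aryne and stabilises negative charge on the adjacent carbon, so that oxygen ends on C8a and the acyl group on C4a with the MOM ethers at C5 and C7. The high temperature favours the acyl shift over protonation of the aryl anion, and MOM ethers are used because they survive hot fluoride.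

Step 13
Reactants: 21 (±)-5,7-bis(methoxymethoxy)-3-[4-methoxy-3-(methoxymethoxy)-5-(3-methylbut-2-enyl)phenyl]chroman-4-one
Product: 22 (3S,4S)-5,7-bis(methoxymethoxy)-3-[4-methoxy-3-(methoxymethoxy)-5-(3-methylbut-2-enyl)phenyl]chroman-4-ol (aryl and hydroxyl cis)
Conditions: RuCl[(S,S)-TsDPEN](p-cymene) (5 mol%), HCO2H/Et3N (5:2), EtOAc, 40 °C
Reagents that add atoms: none
Why: Noyori-type asymmetric transfer hydrogenation with dynamic kinetic resolution: triethylamine equilibrates the C3 epimers of the α-aryl ketone through the enol faster than reduction, the catalyst delivers hydride to the carbonyl face that gives the 4S carbinol and reduces fastest the epimer that leads to the cis product, so C4 is set by catalyst facial control and C3 (S) by catalyst selection between the interconverting enantiomers, while the isolated alkene is not reduced.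

Step 14
Reactants: 22 (3S,4S)-5,7-bis(methoxymethoxy)-3-[4-methoxy-3-(methoxymethoxy)-5-(3-methylbut-2-enyl)phenyl]chroman-4-ol
Product: 23 (3S)-5,7-bis(methoxymethoxy)-3-[4-methoxy-3-(methoxymethoxy)-5-(3-methylbut-2-enyl)phenyl]chroman-4-one
Conditions: Dess–Martin periodinane, NaHCO3, CH2Cl2, 0 °C to rt
Reagents that add atoms: none
Why: Dess–Martin oxidation of the benzylic secondary alcohol under bicarbonate buffer restores the ketone without acid or base able to enolise C3, so the 3S centre is kept and the C4 centre is deliberately erased.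

Step 15
Reactants: 23 (3S)-5,7-bis(methoxymethoxy)-3-[4-methoxy-3-(methoxymethoxy)-5-(3-methylbut-2-enyl)phenyl]chroman-4-one
Product: 24 (3S)-5,7-dihydroxy-3-[3-hydroxy-4-methoxy-5-(3-methylbut-2-enyl)phenyl]chroman-4-one (target)
Conditions: HCl (1.25 M in MeOH), 0 °C to rt
Reagents that add atoms: none
Why: Acid-catalysed acetal exchange with methanol removes the three MOM ethers as dimethoxymethane; the prenyl group has no free ortho phenol to cyclise onto, and dilute acid at low temperature is expected to be too mild to enolise the ketone appreciably, so C3 should stay S.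

**Compound list**

1 | phloroglucinol (benzene-1,3,5-triol) | Oc1cc(O)cc(O)c1 | starting material
2 | 3,5-bis(methoxymethoxy)phenol | COCOc1cc(O)cc(OCOC)c1 | intermediate
3 | 3,5-bis(methoxymethoxy)phenyl N-(propan-2-yl)carbamate | COCOc1cc(OCOC)cc(OC(=O)NC(C)C)c1 | intermediate
4 | 3,5-bis(methoxymethoxy)phenyl N-(tert-butyldimethylsilyl)-N-(propan-2-yl)carbamate | COCOc1cc(OCOC)cc(OC(=O)N(C(C)C)[Si](C)(C)C(C)(C)C)c1 | intermediate
5 | 3,5-bis(methoxymethoxy)-2-(trimethylsilyl)phenyl N-(tert-butyldimethylsilyl)-N-(propan-2-yl)carbamate | COCOc1cc(OCOC)c([Si](C)(C)C)c(OC(=O)N(C(C)C)[Si](C)(C)C(C)(C)C)c1 | intermediate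
6 | 3,5-bis(methoxymethoxy)-2-(trimethylsilyl)phenyl N-(propan-2-yl)carbamate | COCOc1cc(OCOC)c([Si](C)(C)C)c(OC(=O)NC(C)C)c1 | intermediate
7 | 3,5-bis(methoxymethoxy)-2-(trimethylsilyl)phenol (present as its phenoxide) | COCOc1cc(O)c([Si](C)(C)C)c(OCOC)c1 | intermediate
8 | 3,5-bis(methoxymethoxy)-2-(trimethylsilyl)phenyl trifluoromethanesulfonate | COCOc1cc(OCOC)c([Si](C)(C)C)c(OS(=O)(=O)C(F)(F)F)c1 | intermediate
9 | acetovanillone, 1-(4-hydroxy-3-methoxyphenyl)ethanone | CC(=O)c1ccc(O)c(OC)c1 | starting material
10 | 1-(3-bromo-4-hydroxy-5-methoxyphenyl)ethanone | CC(=O)c1cc(Br)c(O)c(OC)c1 | intermediate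
11 | 1-(3-bromo-4,5-dihydroxyphenyl)ethanone | CC(=O)c1cc(O)c(O)c(Br)c1 | intermediate
12 | 1-(3-bromo-5-hydroxy-4-methoxyphenyl)ethanone | CC(=O)c1cc(O)c(OC)c(Br)c1 | intermediate
13 | 1-[3-bromo-4-methoxy-5-(methoxymethoxy)phenyl]ethanone | CC(=O)c1cc(Br)c(OC)c(OCOC)c1 | intermediate
14 | prenylboronic acid pinacol ester, 4,4,5,5-tetramethyl-2-(3-methylbut-2-enyl)-1,3,2-dioxaborolane | CC(C)=CCB1OC(C)(C)C(C)(C)O1 | starting material
15 | 1-[4-methoxy-3-(methoxymethoxy)-5-(3-methylbut-2-enyl)phenyl]ethanone | CC(=O)c1cc(CC=C(C)C)c(OC)c(OCOC)c1 | intermediate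
16 | 1-[4-methoxy-3-(methoxymethoxy)-5-(3-methylbut-2-enyl)phenyl]ethenyl trifluoromethanesulfonate | C=C(OS(=O)(=O)C(F)(F)F)c1cc(CC=C(C)C)c(OC)c(OCOC)c1 | intermediate
17 | acetic 2-[4-methoxy-3-(methoxymethoxy)-5-(3-methylbut-2-enyl)phenyl]prop-2-enoic anhydride | C=C(C(=O)OC(C)=O)c1cc(CC=C(C)C)c(OC)c(OCOC)c1 | intermediate
18 | 2-[4-methoxy-3-(methoxymethoxy)-5-(3-methylbut-2-enyl)phenyl]prop-2-enoic acid | C=C(C(=O)O)c1cc(CC=C(C)C)c(OC)c(OCOC)c1 | intermediate
19 | 3,5-bis(methoxymethoxy)benzyne (1,2-didehydro-3,5-bis(methoxymethoxy)benzene) | COCOC1=CC#CC(OCOC)=C1 | intermediate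
20 | 1-[2-hydroxy-4,6-bis(methoxymethoxy)phenyl]-2-[4-methoxy-3-(methoxymethoxy)-5-(3-methylbut-2-enyl)phenyl]prop-2-en-1-one (present as its caesium phenoxide) | C=C(C(=O)c1c(O)cc(OCOC)cc1OCOC)c1cc(CC=C(C)C)c(OC)c(OCOC)c1 | intermediate
21 | (±)-5,7-bis(methoxymethoxy)-3-[4-methoxy-3-(methoxymethoxy)-5-(3-methylbut-2-enyl)phenyl]chroman-4-one | CC(C)=CCc1cc(C2COc3cc(OCOC)cc(OCOC)c3C2=O)cc(OCOC)c1OC | intermediate
22 | (3S,4S)-5,7-bis(methoxymethoxy)-3-[4-methoxy-3-(methoxymethoxy)-5-(3-methylbut-2-enyl)phenyl]chroman-4-ol (cis) | CC(C)=CCc1cc([C@H]2COc3cc(OCOC)cc(OCOC)c3[C@H]2O)cc(OCOC)c1OC | intermediate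
23 | (3S)-5,7-bis(methoxymethoxy)-3-[4-methoxy-3-(methoxymethoxy)-5-(3-methylbut-2-enyl)phenyl]chroman-4-one | CC(C)=CCc1cc([C@H]2COc3cc(OCOC)cc(OCOC)c3C2=O)cc(OCOC)c1OC | intermediate
24 | (3S)-5,7-dihydroxy-3-[3-hydroxy-4-methoxy-5-(3-methylbut-2-enyl)phenyl]chroman-4-one | COc1c(O)cc([C@H]2COc3cc(O)cc(O)c3C2=O)cc1CC=C(C)C | target

**Step count and risks**

Total step count: 15. Longest linear sequence: 11 steps (steps 5 to 15, from acetovanillone).

Steps most likely to fail:

Step 12. Several processes can divert the cascade: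
- protonation of the aryl anion before the acyl shift, which gives only the aryl ester;
- thermal dimerisation or polymerisation of the 2-arylacrylate;
- cycloaddition or ene reaction of the aryne with the styrene or prenyl alkene;
- arylation of the C3 enolate of 21 by surplus aryne.

The fallback reaches the same enone phenoxide without an aryne, sets out from 16 and rejoins the route at 21. Commercial 2,4,6-trihydroxybenzaldehyde is bis-protected with MOMCl and i-Pr2NEt (the hydrogen-bonded ortho hydroxyl stays free) to give 2-hydroxy-4,6-bis(methoxymethoxy)benzaldehyde F1. Silylation with TBSCl and imidazole in DMF gives 2-(tert-butyldimethylsilyloxy)-4,6-bis(methoxymethoxy)benzaldehyde F2. Vinyl triflate 16 is added to F2 under Nozaki–Hiyama–Kishi conditions (CrCl2, NiCl2 cat., DMF, rt) to give (±)-1-[2-(tert-butyldimethylsilyloxy)-4,6-bis(methoxymethoxy)phenyl]-2-[4-methoxy-3-(methoxymethoxy)-5-(3-methylbut-2-enyl)phenyl]prop-2-en-1-ol F3. Dess–Martin oxidation gives 1-[2-(tert-butyldimethylsilyloxy)-4,6-bis(methoxymethoxy)phenyl]-2-[4-methoxy-3-(methoxymethoxy)-5-(3-methylbut-2-enyl)phenyl]prop-2-en-1-one F4. Bu4NF in THF then removes the silyl group, and the phenoxide of 20 should close by oxa-Michael addition to 21.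

Step 3. Lithiation may stray to the carbon between the two MOM ethers, and the silyl triflate used for N-silylation may activate a MOM acetal. The fallback installs the silyl group by ortho-bromination and a retro-Brook shift; it sets out from 2 and rejoins the route at 8. Amine-mediated ortho-bromination of 2 (NBS, i-Pr2NH cat., CH2Cl2, low temperature) gives 2-bromo-3,5-bis(methoxymethoxy)phenol F5. Hexamethyldisilazane in hot THF gives [2-bromo-3,5-bis(methoxymethoxy)phenoxy]trimethylsilane F6. n-BuLi at −100 °C then effects bromine–lithium exchange and the 1,3 O-to-C silyl shift to the lithium salt of 7, which is triflated with Tf2O to give 8.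

Step 15. Acid-catalysed enolisation of the α-aryl ketone may erode the configuration at C3, and the acid may add to the prenyl alkene. The fallback exchanges the protecting groups while the material is still racemic, so that the last step uses fluoride instead of acid; it sets out from 21 and rejoins the route at 24.
- The MOM ethers of 21 are removed with HCl in MeOH to give (±)-5,7-dihydroxy-3-[3-hydroxy-4-methoxy-5-(3-methylbut-2-enyl)phenyl]chroman-4-one F7.
- TBSOTf and 2,6-lutidine give (±)-5,7-bis(tert-butyldimethylsilyloxy)-3-[3-(tert-butyldimethylsilyloxy)-4-methoxy-5-(3-methylbut-2-enyl)phenyl]chroman-4-one F8.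
- The conditions of step 13 give (3S,4S)-5,7-bis(tert-butyldimethylsilyloxy)-3-[3-(tert-butyldimethylsilyloxy)-4-methoxy-5-(3-methylbut-2-enyl)phenyl]chroman-4-ol F9.
- The conditions of step 14 give (3S)-5,7-bis(tert-butyldimethylsilyloxy)-3-[3-(tert-butyldimethylsilyloxy)-4-methoxy-5-(3-methylbut-2-enyl)phenyl]chroman-4-one F10.
- Et3N·3HF in THF at rt then frees the three phenols to give 24.

**Further compounds**

F1 | step 12 | 2-hydroxy-4,6-bis(methoxymethoxy)benzaldehyde | O=Cc1c(O)cc(OCOC)cc1OCOC
F2 | step 12 | 2-(tert-butyldimethylsilyloxy)-4,6-bis(methoxymethoxy)benzaldehyde | O=Cc1c(O[Si](C)(C)C(C)(C)C)cc(OCOC)cc1OCOC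
F3 | step 12 | (±)-1-[2-(tert-butyldimethylsilyloxy)-4,6-bis(methoxymethoxy)phenyl]-2-[4-methoxy-3-(methoxymethoxy)-5-(3-methylbut-2-enyl)phenyl]prop-2-en-1-ol | C=C(C(O)c1c(O[Si](C)(C)C(C)(C)C)cc(OCOC)cc1OCOC)c1cc(CC=C(C)C)c(OC)c(OCOC)c1
F4 | step 12 | 1-[2-(tert-butyldimethylsilyloxy)-4,6-bis(methoxymethoxy)phenyl]-2-[4-methoxy-3-(methoxymethoxy)-5-(3-methylbut-2-enyl)phenyl]prop-2-en-1-one | C=C(C(=O)c1c(O[Si](C)(C)C(C)(C)C)cc(OCOC)cc1OCOC)c1cc(CC=C(C)C)c(OC)c(OCOC)c1
F5 | step 3 | 2-bromo-3,5-bis(methoxymethoxy)phenol | COCOc1cc(O)c(Br)c(OCOC)c1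
F6 | step 3 | [2-bromo-3,5-bis(methoxymethoxy)phenoxy]trimethylsilane | COCOc1cc(O[Si](C)(C)C)c(Br)c(OCOC)c1
F7 | step 15 | (±)-5,7-dihydroxy-3-[3-hydroxy-4-methoxy-5-(3-methylbut-2-enyl)phenyl]chroman-4-one | COc1c(O)cc(C2COc3cc(O)cc(O)c3C2=O)cc1CC=C(C)C
F8 | step 15 | (±)-5,7-bis(tert-butyldimethylsilyloxy)-3-[3-(tert-butyldimethylsilyloxy)-4-methoxy-5-(3-methylbut-2-enyl)phenyl]chroman-4-one | COc1c(O[Si](C)(C)C(C)(C)C)cc(C2COc3cc(O[Si](C)(C)C(C)(C)C)cc(O[Si](C)(C)C(C)(C)C)c3C2=O)cc1CC=C(C)C
F9 | step 15 | (3S,4S)-5,7-bis(tert-butyldimethylsilyloxy)-3-[3-(tert-butyldimethylsilyloxy)-4-methoxy-5-(3-methylbut-2-enyl)phenyl]chroman-4-ol | COc1c(O[Si](C)(C)C(C)(C)C)cc([C@H]2COc3cc(O[Si](C)(C)C(C)(C)C)cc(O[Si](C)(C)C(C)(C)C)c3[C@H]2O)cc1CC=C(C)C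
F10 | step 15 | (3S)-5,7-bis(tert-butyldimethylsilyloxy)-3-[3-(tert-butyldimethylsilyloxy)-4-methoxy-5-(3-methylbut-2-enyl)phenyl]chroman-4-one | COc1c(O[Si](C)(C)C(C)(C)C)cc([C@H]2COc3cc(O[Si](C)(C)C(C)(C)C)cc(O[Si](C)(C)C(C)(C)C)c3C2=O)cc1CC=C(C)C
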